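Read the flasks below as one series in the charge of free catalyst, with a fork in the round at catalyst intermediate A.

    substrate + free catalyst → catalyst intermediate A (k1 = 4100 M⁻¹ s⁻¹)
    partner + catalyst intermediate A → catalyst intermediate B (k2 = 4800 M⁻¹ s⁻¹)
    catalyst intermediate B → released group + catalyst intermediate C (k3 = 370 s⁻¹)
    catalyst intermediate C ⇌ free catalyst + target (K4 = 0.0019 M, k4 = 200 s⁻¹)
    catalyst intermediate A + capture agent → trapped intermediate (k5 = 3600 M⁻¹ s⁻¹)
    partner + protic impurity → quenched reagent (k6 = 160 M⁻¹ s⁻¹)

in all of them: substrate 5.0 mM; partner 5.25 mM (in portions, 3); capture agent 0.250 mM; protic impurity 0.500 mM; time 40 s
- north-east: free catalyst 25 µM; the portions of partner follow each other after 3.0 s, the first at the start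
- south-east: free catalyst 80 µM; the portions of partner follow each other after 3.0 s, the first at the start
- west: free catalyst 250 µM; the portions of partner follow each other after 3.0 s, the first at the start
- north: free catalyst 600 µM; the portions of partner follow each other after 3.0 s, the first at the start
- north-west: free catalyst 2000 µM; the portions of partner follow each other after 3.0 s, the first at the start

* amount of target at the end, in percent of the substrate charged for north-east, south-east, west, north, north-west, in this order
* the course of these numbers from the first flask to the last (hardly changes / rises, then falls / rises all the way / falls, then rises / falls all the way)

- "hardly changes" means that all values lie within two and a half points (for a concentration: within two and a half percent of the largest)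
- run time (north-east): 40 s

You want a quick number for north-east, so count what one catalyst does before it is lost. At catalyst intermediate A the round forks: partner carries it forward by step 2, or capture agent removes it by step 5. Set the first portion of partner, 1.75 mM, against the charged 0.250 mM of capture agent, and the forward rate over the capture rate comes to 9.33; call this ratio the turnovers before capture, the partition ratio of that fork. Use the first portion because a round takes about 0.168 s, so that in north-east those turnovers last 1.57 s, less than the 3.0 s before the next portion and less than the 8.7 s half-life of partner under step 6 alone; leave the protic impurity out as a correction not taken.

Add the fall of the capture agent as a correction to that count, since each lost catalyst takes one capture agent and the ratio grows as that level drops. Integrating over the fall gives target = ratio × capture charge × ln(capture charge / (capture charge − catalyst charge)), which for north-east is 4.92% of the substrate, and that is my number. Stop there for the richer flasks, because in west the catalyst charge 250 µM equals the capture charge and the logarithm fails, so I offer no figure from west onward.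

Your forecast reads 6.5%, 24%, 82%, 89% and 72%, with the course rises, then falls, and its ground at the low end is that “the catalyst is killed after about a dozen turnovers”. So we differ on north-east, your 6.5% against my 4.92%.

The flasks give 5.27%, 18.3%, 80.2%, 90.1% and 72.1%, and the course is rises, then falls.

North-east stops at 5.27% with the capture step as the main reason, for the simulated run without that step reaches 70.6% in the same flask. With the step in place, north-east made 10.5 turnovers per catalyst charged, more than the 9.33 counted at the fork. Carry the same ratio and its logarithm to south-east, where 80 µM of catalyst gives 18.0% of the substrate, and the flask holds 18.3%.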